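A small charge of free catalyst, 3.9 mM, had carried the north-west flask to 100.4% over-reaction product, and I asked what that run said about the price of a product in partner.

- north-west: starting material 0.013 M (in portions, 2); partner 0.026 M; free catalyst 3.9 mM; run made earlier; portions every 2.0 min
- flask: starting material 0.026 M (in portions, 2); partner 0.0260 M; free catalyst 3.9 mM; time 15 h; the portions of starting material follow each other after 2.0 min, the first at the start

north-west run (percent of the starting material charged)

| time / h | over-reaction product / % | target / % |
|---|---|---|
| 0.250 | 89.1 | 8.0 |
| 0.500 | 98.7 | 0.5 |
| 1.33 | 101.5 | 0 |
| 3.00 | 100.4 | 0.1 |

(standard deviation of a reading: 0.5 percentage points)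

- the analysis behind the earlier runs scatters by 0.5 percentage points, standard deviation
- the reaction counts as stopped when no species that holds the starting material changes by six tenths of a point or more over the second half of the time

* at 15 h, what has stopped the reaction, if anything has (no working catalyst is left / the partner has run out first / forward and back rates have come level / it is still moving / all of the starting material has reacted)
* amount of over-reaction product at 15 h, in percent of the starting material charged

The north-west run cannot have spent more partner than it was charged, so 1.99, as read at 3.00 h, was the price ceiling, the upper bound on partner spent per over-reaction product formed. Its missing product fell with a constant of 8.87 h⁻¹ up to 0.250 h and 8.51 h⁻¹ after it. Within the scatter, these readings showed no slowing as the partner ran down, so I let target go on to over-reaction product without partner.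

I then drew the new flask's curve. I took the north-west slope at the same catalyst, 0.115 M h⁻¹. At the ceiling price, the partner (the limiting reagent) bought a level of 50.2%, reached at a knee near 6.79 min. The second portion, at 2.0 min, fell on this rise, earlier than the knee. After that I drew a flat line to 15 h, with starting material left over, and I held that level as my floor.

The forecast, with “each over-reaction product costing two partners”, gave "the partner has run out first" and 33%, lower than my floor. The flask gave "the partner has run out first", with 0% of the partner left and 58.5% over-reaction product, and starting material stood at 41.5% by 0.750 h.

    catalyst intermediate B → catalyst intermediate C (k = 0.917 s⁻¹)
    partner + free catalyst → catalyst intermediate A (k = 3.16 M⁻¹ s⁻¹)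
    catalyst intermediate A → released group + catalyst intermediate B (k = 0.339 s⁻¹)
    catalyst intermediate D → free catalyst + target (k = 0.0758 s⁻¹)
    free catalyst + target → free catalyst + over-reaction product (k = 2.04 M⁻¹ s⁻¹)
    starting material + catalyst intermediate C ⇌ catalyst intermediate D (K = 117 M⁻¹, k = 3.74 M⁻¹ s⁻¹)
    2 partner → self-condensation product (k = 0.160 M⁻¹ s⁻¹)

The flask's price came to 1.71, below the ceiling of 1.99. In this flask each product took one partner, as the 0.0152 M of released group shows, and the correction was partner lost in pairs to 0.00540 M of self-condensation product. Without the conversion of two partner into self-condensation product, the flask converted >99.9% of the starting material instead of 58.5%. The rate of that conversion goes with [partner] squared. The neighbour flask with 0.016 M of partner had a floor of 30.9% and gave 45.0%, a price of 1.37, with self-condensation product down to 0.00215 M.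

Readings and results were computed for an exercise; scatter was added.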